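## The problem

Atom labels used throughout: ring A = C1–C6 (C4=C5 alkene, CH3 on C4); ring B = C1, C6, C7, C8, C9, C10 (CH3 and NHCHO on C10); oxane = O, C11 (CH3, bonded to C7), C12, C13, C14 (Cl), C15 (two CH3).

- The skeleton is a cis-fused octahydronaphthalene whose only alkene (C4=C5) lies next to the ring-fusion carbon C6. Ring B carries four contiguous stereocentres (C10, C1, C6, C7).
- C7 is bonded to the quaternary ether carbon C11, so the C7–C11 bond joins a tertiary to a fully substituted carbon and is the most congested bond of the molecule.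
- C11 and C14 sit in the oxane, outside the decalin. No ring relays configuration to them, so both need reagent control. C7 can control C6 and C1, and the finished ring can control C10.
- In the conformer with the oxanyl group equatorial, the C1–C2 bond is axial on ring B. A reagent therefore reaches a trigonal C10 from the opposite, axial α-face, and whichever group is added last to C10 ends up axial. The target has CH3 axial and N equatorial (cis to C2), so nitrogen must be on C10 before the methyl group arrives.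
- A chloronium closure of the oxane through a chair would place the large C7 substituent of C11 equatorial and chlorine equatorial, i.e. Cl trans to C7. The target has Cl cis to C7, so C14 cannot be left to the ring-closing transition state.
- Fragile features: the secondary chloride beside quaternary C15 (ionisation, oxygen participation with ring contraction, elimination); the trisubstituted alkene (electrophilic chlorine, strong acid); the cis ring fusion while C10 is a carbonyl (epimerisation at C1 to the more stable trans-decalin); the tertiary-alkyl formamide.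

## Retrosynthesis

**C10–CH3 and N–CHO (18 ⇒ 16 ⇒ 15 ⇒ 14).** The formyl group is removed first, then the C10–CH3 bond is cut, not the C10–N bond. This leads to the N-sulfinyl ketimine 15 and the cis-decalone 14. The alternative cut (C10–N from a C10 cation or tertiary alcohol) would bring nitrogen in last on the α-face and give the C10 epimer. The forward reaction needs only axial methyl delivery, which substrate and auxiliary both favour.

**C1–C6 and C2–C3 (14 ⇒ 13).** Ring A is a cyclohexene whose alkene is flanked by the fusion carbon C6, and C10 is a carbonyl conjugated to C1=C2 in the open form. This is the retron of an intramolecular Diels–Alder reaction of the deca-1,7,9-trien-3-one 13. One operation closes both rings and sets C6 and C1 from C7. The precursor 13 has no carbocycle and only three stereocentres (C7, C11, C14), all set by reagents. Cutting ring B alone (for example by metathesis) would leave C1 and C6 to be made separately.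

**Diene and dienophile arms (13 ⇒ 12 ⇒ 11 ⇒ 10 ⇒ 9 ⇒ 8).** The enone comes from allylic alcohol 12 (oxidation), the C10–C1 bond from vinyl addition to aldehyde 10. The diene comes from vinyl iodide 11/9 by cross-coupling (C4–C5 bond) and olefination of aldehyde 8 (C5=C6 bond). Both arms thus grow from the two carbons attached to C7. The acid step (acetal hydrolysis, 9 ⇒ 10) is placed before the diene exists.

**O–C15 (8 ⇒ 7 ⇒ 6).** The oxane is cut at the O–C15 bond, in the forward sense an SN1 capture of a tertiary C15 cation by the C11 hydroxyl of dichloride 6. This cut is preferred over a chloronium closure of an alkene because C15 is not stereogenic. The ring closure then creates no stereocentre, and C11 and C14 keep the configurations given to them earlier.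

**C7–C8 (6 ⇒ 5).** The C7–C8 bond is cut to the 2,3-epoxy alcohol 5 and a three-carbon Grignard reagent. One SN2 event sets C7 by inversion, and the epoxide C–O bond that survives becomes the C11–O bond of the target. No aldol or ketone addition could distinguish CH3 from CH2 at C11 as cleanly.

**Epoxide, C14–Cl and the terpene (5 ⇒ 4 ⇒ 3 ⇒ 2 ⇒ 1).** The epoxide of 5 comes from allylic alcohol 4 by asymmetric epoxidation. The vicinal dichloride of 4/3 comes from epoxide 2 with inversion at C14, and 2 from geranyl acetate 1 by a second catalytic epoxidation. Compound 1 supplies C6, C7, C11–C15 and three methyl groups in the right order.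

## Roads not taken

**Alternative 1 (the most obvious):** the same [4+2] cut, but on trienone A1 that still carries the open side chain (tertiary C11 carbinol and the C14=C15 alkene).
- Forward: cyclisation to decalone A2, methyl addition to carbinol A3, Ritter-type amination at C10, then a final chloroetherification.
- Why the chosen plan is better: (i) in A3 nitrogen arrives last, from the α-face of the C10 cation, and gives the C10 epimer. (ii) The chloronium closure sets C14 in a chair that puts the decalinyl group equatorial, which gives the C14 epimer with no reagent handle. (iii) Electrophilic chlorine and the cationic amination both meet the C4=C5 alkene. The chosen route reverses the order at C10, fixes C14 by a catalyst and closes the oxane before any other alkene is present.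

**Alternative 2:** union of two monoterpene halves by cutting C6–C7, C9–C10 and C10–N.
- Forward: menthadienol A4 and oxanylacetic acid A5 give ester A6. An Ireland–Claisen rearrangement moves the C4 carbinol to a new C6–C7 bond and creates the C4=C5 alkene. Conversion to a vinyl ketone and ring-closing metathesis (second-generation Grubbs catalyst) gives enone A7. Reduction and an allyl cyanate-to-isocyanate rearrangement then carry the C8 carbinol to the C10–N bond.
- Why not: for a cyclohexenyl ester, the chair (one ketene acetal geometry) and the boat (the other) both place the oxanyl group on the β-face, i.e. the C7 epimer. Correcting C7 by enolisation next to the ring oxygen invites β-elimination that opens the oxane. The route also needs the scarcer limonene enantiomer series and about four more steps.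

**Alternative 3:** ring A built onto a preformed ring B by cutting C1–C2 and C5–C6.
- Forward: the dearomatised dienone A8 already has N and CH3 on C10. A Diels–Alder reaction on the face syn to nitrogen gives adduct A9 with C10, C1 and C6 correct relative to each other.
- Why not: the new alkene forms at C3=C4, not C4=C5, so a transposition is needed. A8 is achiral, so absolute control needs a chiral catalyst. C7 arrives as a carbonyl, and turning it into a CH bonded to the quaternary ether carbon C11 has no stereocontrolled solution. The chosen route obtains C7 and C11 together from one epoxide.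

Key step: step 12

Assumption: geranyl acetate, the D-fructose-derived epoxidation ketone, L-(+)-diethyl tartrate, (R)-tert-butanesulfinamide and a THF solution of the dioxanylethyl Grignard reagent are taken as purchasable; the target is (1R,4R,4aR,8aS) in naphthalene numbering with a (2S,5S)-oxane, as the SMILES requires.

## Route

Step 1
Reactants: 1 geranyl acetate [(2E)-3,7-dimethylocta-2,6-dien-1-yl acetate]
Product: 2 (2E)-5-[(2R)-3,3-dimethyloxiran-2-yl]-3-methylpent-2-en-1-yl acetate
Conditions: 1,2:4,5-di-O-isopropylidene-D-erythro-2,3-hexodiulo-2,6-pyranose (30 mol %), KHSO5 (Oxone), K2CO3, Bu4NHSO4, MeCN–CH2(OMe)2–aq. Na2B4O7, 0 °C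
Reagents that add atoms: potassium peroxymonosulfate [K+].[O-]S(=O)(=O)OO
Why: Shi asymmetric epoxidation; the dioxirane takes the electron-rich distal alkene because the 2,3-alkene is deactivated by the allylic acetate, and the spiro transition state of the D-fructose-derived ketone should give the (R)-epoxide at C14.

Step 2
Reactants: 2 (2E)-5-[(2R)-3,3-dimethyloxiran-2-yl]-3-methylpent-2-en-1-yl acetate
Product: 3 (2E,6S)-6,7-dichloro-3,7-dimethyloct-2-en-1-yl acetate
Conditions: Ph3PCl2, 2,6-lutidine (cat.), CH2Cl2, 0 → 23 °C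
Reagents that add atoms: dichlorotriphenylphosphorane ClP(Cl)(c1ccccc1)(c1ccccc1)c1ccccc1
Why: Appel-type deoxydichlorination of an epoxide; chloride opens the phosphorus-activated epoxide at the tertiary carbon and the secondary alkoxyphosphonium is then displaced with inversion (directly or through the chloronium), so the (R)-C–O bond becomes the (S)-C–Cl bond of C14.

Step 3
Reactants: 3 (2E,6S)-6,7-dichloro-3,7-dimethyloct-2-en-1-yl acetate
Product: 4 (2E,6S)-6,7-dichloro-3,7-dimethyloct-2-en-1-ol
Conditions: K2CO3 (cat.), MeOH, 0 °C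
Reagents that add atoms: none
Why: Methanolysis (transesterification) of the acetate; the β-chlorine retards ionisation of the tertiary chloride, so the dichloride should survive cold, weakly basic methanol.

Step 4
Reactants: 4 (2E,6S)-6,7-dichloro-3,7-dimethyloct-2-en-1-ol
Product: 5 [(2S,3S)-3-[(3S)-3,4-dichloro-4-methylpentyl]-3-methyloxiran-2-yl]methanol
Conditions: Ti(OiPr)4 (10 mol %), L-(+)-diethyl tartrate (12 mol %), t-BuOOH, 4 Å molecular sieves, CH2Cl2, −20 °C
Reagents that add atoms: tert-butyl hydroperoxide CC(C)(C)OO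
Why: Sharpless asymmetric epoxidation of an (E)-trisubstituted allylic alcohol; L-(+)-tartrate gives the (2S,3S)-epoxide, which fixes C11 (this C–O bond is never broken again) and prepares C7 for inversion.

Step 5
Reactants: 5 [(2S,3S)-3-[(3S)-3,4-dichloro-4-methylpentyl]-3-methyloxiran-2-yl]methanol
Product: 6 (2R,3S,6S)-6,7-dichloro-2-[2-(1,3-dioxan-2-yl)ethyl]-3,7-dimethyloctane-1,3-diol
Conditions: [2-(1,3-dioxan-2-yl)ethyl]MgBr (3.5 equiv), CuI (15 mol %), THF, −30 → 0 °C; aq. NH4Cl
Reagents that add atoms: [2-(1,3-dioxan-2-yl)ethyl]magnesium bromide Br[Mg]CCC1OCCCO1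
Why: Copper-catalysed Grignard opening of a 2,3-epoxy alcohol; the organocopper attacks the less substituted epoxide carbon (C7) in an SN2 sense with inversion, which sets C7 next to C11 in one event. The alkyl chlorides should be inert at this temperature.

Step 6
Reactants: 6 (2R,3S,6S)-6,7-dichloro-2-[2-(1,3-dioxan-2-yl)ethyl]-3,7-dimethyloctane-1,3-diol
Product: 7 (2R)-2-[(2S,5S)-5-chloro-2,6,6-trimethyloxan-2-yl]-4-(1,3-dioxan-2-yl)butan-1-ol
Conditions: AgOSO2CF3 (1.2 equiv), 2,6-di-tert-butyl-4-methylpyridine (1.5 equiv), CH2Cl2, −40 → 0 °C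
Reagents that add atoms: none
Why: Silver-assisted SN1 etherification; silver removes only the tertiary chloride and the β-chloro cation (chloronium) is captured at its tertiary carbon by the C11 hydroxyl to close the six-membered ring. No stereocentre is formed or broken, so C11 (step 4) and C14 (steps 1 and 2) are carried into the oxane unchanged.

Step 7
Reactants: 7 (2R)-2-[(2S,5S)-5-chloro-2,6,6-trimethyloxan-2-yl]-4-(1,3-dioxan-2-yl)butan-1-ol
Product: 8 (2S)-2-[(2S,5S)-5-chloro-2,6,6-trimethyloxan-2-yl]-4-(1,3-dioxan-2-yl)butanal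
Conditions: TEMPO (10 mol %), PhI(OAc)2, CH2Cl2, 23 °C
Reagents that add atoms: none
Why: Nitroxyl-catalysed oxidation of a primary alcohol under non-basic conditions, so C7 (α to the aldehyde, β to the ring oxygen) is neither epimerised nor eliminated; the descriptor changes only because CHO outranks the oxanyl carbon.

Step 8
Reactants: 8 (2S)-2-[(2S,5S)-5-chloro-2,6,6-trimethyloxan-2-yl]-4-(1,3-dioxan-2-yl)butanal
Product: 9 2-[(3R,4E)-3-[(2S,5S)-5-chloro-2,6,6-trimethyloxan-2-yl]-5-iodopent-4-en-1-yl]-1,3-dioxane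
Conditions: CrCl2 (6 equiv), CHI3 (2 equiv), THF, 0 °C
Reagents that add atoms: iodoform IC(I)I
Why: Takai olefination; addition of the geminal dichromium species and anti elimination should give the (E)-vinyl iodide, and the non-basic medium leaves C7 untouched.

Step 9
Reactants: 9 2-[(3R,4E)-3-[(2S,5S)-5-chloro-2,6,6-trimethyloxan-2-yl]-5-iodopent-4-en-1-yl]-1,3-dioxane
Product: 10 (4R,5E)-4-[(2S,5S)-5-chloro-2,6,6-trimethyloxan-2-yl]-6-iodohex-5-enal
Conditions: 1 M aq. HCl, THF, 35 °C
Reagents that add atoms: water O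
Why: Acid hydrolysis of the cyclic acetal, placed before the acid-sensitive diene is made; the tertiary ether, the alkyl chloride and the vinyl iodide should tolerate dilute acid.

Step 10
Reactants: 10 (4R,5E)-4-[(2S,5S)-5-chloro-2,6,6-trimethyloxan-2-yl]-6-iodohex-5-enal
Product: 11 (6R,7E)-6-[(2S,5S)-5-chloro-2,6,6-trimethyloxan-2-yl]-8-iodoocta-1,7-dien-3-ol as both C3 epimers
Conditions: CH2=CHMgBr, THF, −78 °C
Reagents that add atoms: vinylmagnesium bromide C=C[Mg]Br
Why: Grignard 1,2-addition to the aldehyde; the mixed carbinol centre is erased by oxidation in step 12, and no iodine–magnesium exchange is expected at −78 °C.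

Step 11
Reactants: 11 (6R,7E)-6-[(2S,5S)-5-chloro-2,6,6-trimethyloxan-2-yl]-8-iodoocta-1,7-dien-3-ol as both C3 epimers
Product: 12 (6R,7E)-6-[(2S,5S)-5-chloro-2,6,6-trimethyloxan-2-yl]-9-methyldeca-1,7,9-trien-3-ol as both C3 epimers
Conditions: isopropenyl-B(pin), Pd(PPh3)4 (5 mol %), K3PO4, THF–H2O, 50 °C
Reagents that add atoms: 4,4,5,5-tetramethyl-2-(prop-1-en-2-yl)-1,3,2-dioxaborolane CC(=C)B1OC(C)(C)C(C)(C)O1
Why: Suzuki–Miyaura coupling with retention of alkene geometry gives the (E)-2-methyl-1,3-diene; the secondary alkyl chloride should not add to zerovalent palladium under these conditions.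

Step 12
Reactants: 12 (6R,7E)-6-[(2S,5S)-5-chloro-2,6,6-trimethyloxan-2-yl]-9-methyldeca-1,7,9-trien-3-ol as both C3 epimers
Product: 14 (4R,4aS,8aS)-4-[(2S,5S)-5-chloro-2,6,6-trimethyloxan-2-yl]-6-methyl-3,4,4a,7,8,8a-hexahydronaphthalen-1(2H)-one, via trienone 13 (not isolated)
Conditions: Dess–Martin periodinane, CH2Cl2, 0 °C; then toluene, 23 → 40 °C
Reagents that add atoms: none
Why: Oxidation unmasks the vinyl ketone, and trienone 13 undergoes a concerted, asynchronous, normal-demand intramolecular Diels–Alder reaction (diene C3=C4–C5=C6, dienophile C1=C2 activated by the C10 carbonyl in the tether); the closest known reaction type is the cyclisation of deca-1,7,9-trien-3-ones to cis-fused octalones. Ring A is closed as the new cyclohexene by the two forming bonds C2–C3 and C1–C6, and ring B is closed by the C1–C6 bond through the four-atom tether C7–C10 in the fused mode with a chair-like tether. C6 is set by C7: the C7–H bond eclipses the diene plane to minimise allylic 1,3-strain, the tether leaves towards the dienophile and the oxanyl group points away, so H6 and H7 end up anti (oxanyl trans to C5). C1 is set by the endo position of the tether carbonyl under the diene, which gives the cis ring fusion. The step therefore needs endo over exo closure and one diene face; the first is secured by the carbonyl lying inside the tether, the second by the size of the quaternary C11 substituent on C7. The alkyl chloride, the tertiary ether and the product alkene should be inert at 40 °C, and ketone 14 is kept away from base because its cis fusion is the less stable one.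

Step 13
Reactants: 14 (4R,4aS,8aS)-4-[(2S,5S)-5-chloro-2,6,6-trimethyloxan-2-yl]-6-methyl-3,4,4a,7,8,8a-hexahydronaphthalen-1(2H)-one
Product: 15 (R)-N-[(1E,4R,4aR,8aS)-4-[(2S,5S)-5-chloro-2,6,6-trimethyloxan-2-yl]-6-methyl-3,4,4a,7,8,8a-hexahydronaphthalen-1(2H)-ylidene]-2-methylpropane-2-sulfinamide
Conditions: (R)-t-BuS(O)NH2, Ti(OEt)4, THF, 60 °C
Reagents that add atoms: (R)-2-methylpropane-2-sulfinamide CC(C)(C)[S@](N)=O
Why: Titanium-mediated condensation to the N-tert-butanesulfinyl ketimine, with sulfur anti to the branched C1; this puts nitrogen on C10 before the methyl group.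

Step 14
Reactants: 15 (R)-N-[(1E,4R,4aR,8aS)-4-[(2S,5S)-5-chloro-2,6,6-trimethyloxan-2-yl]-6-methyl-3,4,4a,7,8,8a-hexahydronaphthalen-1(2H)-ylidene]-2-methylpropane-2-sulfinamide
Product: 16 (R)-N-[(1R,4R,4aR,8aS)-4-[(2S,5S)-5-chloro-2,6,6-trimethyloxan-2-yl]-1,6-dimethyl-1,2,3,4,4a,7,8,8a-octahydronaphthalen-1-yl]-2-methylpropane-2-sulfinamide
Conditions: AlMe3 (1.1 equiv), toluene, −78 °C; then CH3Li (2 equiv), −78 °C
Reagents that add atoms: methyllithium [Li]C
Why: 1,2-Addition of an organolithium to an aluminium-activated N-sulfinyl ketimine; methyl should enter axially on the α-face, anti to the axial C1–C2 bond, and the six-membered chelate of the (R)-sulfinyl group directs to the same face (matched pair). Nitrogen is thus left equatorial and cis to C2, which sets C10.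

Step 15
Reactants: 16 (R)-N-[(1R,4R,4aR,8aS)-4-[(2S,5S)-5-chloro-2,6,6-trimethyloxan-2-yl]-1,6-dimethyl-1,2,3,4,4a,7,8,8a-octahydronaphthalen-1-yl]-2-methylpropane-2-sulfinamide
Product: 18 N-[(1R,4R,4aR,8aS)-4-[(2S,5S)-5-chloro-2,6,6-trimethyloxan-2-yl]-1,6-dimethyl-1,2,3,4,4a,7,8,8a-octahydronaphthalen-1-yl]formamide, via amine hydrochloride 17 (not isolated)
Conditions: HCl (4 M in dioxane, 2 equiv), MeOH, 0 °C; evaporate; then HCO2CH2CF3, Et3N, CH2Cl2, 23 → 40 °C
Reagents that add atoms: 2,2,2-trifluoroethyl formate O=COCC(F)(F)F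
Why: Acidic methanolysis of the sulfinamide, then N-formylation of the hindered primary amine with an activated formate; no stereocentre is touched.

## Compound list

1 | geranyl acetate, (2E)-3,7-dimethylocta-2,6-dien-1-yl acetate | CC(=O)OC/C=C(\C)CCC=C(C)C | starting material
2 | (2E)-5-[(2R)-3,3-dimethyloxiran-2-yl]-3-methylpent-2-en-1-yl acetate | CC(=O)OC/C=C(\C)CC[C@H]1OC1(C)C | intermediate
3 | (2E,6S)-6,7-dichloro-3,7-dimethyloct-2-en-1-yl acetate | CC(=O)OC/C=C(\C)CC[C@H](Cl)C(C)(C)Cl | intermediate
4 | (2E,6S)-6,7-dichloro-3,7-dimethyloct-2-en-1-ol | OC/C=C(\C)CC[C@H](Cl)C(C)(C)Cl | intermediate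
5 | [(2S,3S)-3-[(3S)-3,4-dichloro-4-methylpentyl]-3-methyloxiran-2-yl]methanol | OC[C@@H]1O[C@@]1(C)CC[C@H](Cl)C(C)(C)Cl | intermediate
6 | (2R,3S,6S)-6,7-dichloro-2-[2-(1,3-dioxan-2-yl)ethyl]-3,7-dimethyloctane-1,3-diol | OC[C@H]([C@](O)(C)CC[C@H](Cl)C(C)(C)Cl)CCC1OCCCO1 | intermediate
7 | (2R)-2-[(2S,5S)-5-chloro-2,6,6-trimethyloxan-2-yl]-4-(1,3-dioxan-2-yl)butan-1-ol | OC[C@H]([C@]2(C)CC[C@H](Cl)C(C)(C)O2)CCC1OCCCO1 | intermediate
8 | (2S)-2-[(2S,5S)-5-chloro-2,6,6-trimethyloxan-2-yl]-4-(1,3-dioxan-2-yl)butanal | O=C[C@H]([C@]2(C)CC[C@H](Cl)C(C)(C)O2)CCC1OCCCO1 | intermediate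
9 | 2-[(3R,4E)-3-[(2S,5S)-5-chloro-2,6,6-trimethyloxan-2-yl]-5-iodopent-4-en-1-yl]-1,3-dioxane | I/C=C/[C@H]([C@]2(C)CC[C@H](Cl)C(C)(C)O2)CCC1OCCCO1 | intermediate
10 | (4R,5E)-4-[(2S,5S)-5-chloro-2,6,6-trimethyloxan-2-yl]-6-iodohex-5-enal | I/C=C/[C@H]([C@]2(C)CC[C@H](Cl)C(C)(C)O2)CCC=O | intermediate
11 | (6R,7E)-6-[(2S,5S)-5-chloro-2,6,6-trimethyloxan-2-yl]-8-iodoocta-1,7-dien-3-ol, both C3 epimers | I/C=C/[C@H]([C@]2(C)CC[C@H](Cl)C(C)(C)O2)CCC(O)C=C | intermediate
12 | (6R,7E)-6-[(2S,5S)-5-chloro-2,6,6-trimethyloxan-2-yl]-9-methyldeca-1,7,9-trien-3-ol, both C3 epimers | CC(=C)/C=C/[C@H]([C@]2(C)CC[C@H](Cl)C(C)(C)O2)CCC(O)C=C | intermediate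
13 | (6R,7E)-6-[(2S,5S)-5-chloro-2,6,6-trimethyloxan-2-yl]-9-methyldeca-1,7,9-trien-3-one | CC(=C)/C=C/[C@H]([C@]2(C)CC[C@H](Cl)C(C)(C)O2)CCC(=O)C=C | intermediate
14 | (4R,4aS,8aS)-4-[(2S,5S)-5-chloro-2,6,6-trimethyloxan-2-yl]-6-methyl-3,4,4a,7,8,8a-hexahydronaphthalen-1(2H)-one | CC1=C[C@H]2[C@H]([C@]3(C)CC[C@H](Cl)C(C)(C)O3)CCC(=O)[C@H]2CC1 | intermediate
15 | (R)-N-[(1E,4R,4aR,8aS)-4-[(2S,5S)-5-chloro-2,6,6-trimethyloxan-2-yl]-6-methyl-3,4,4a,7,8,8a-hexahydronaphthalen-1(2H)-ylidene]-2-methylpropane-2-sulfinamide | CC1=C[C@H]2[C@H]([C@]3(C)CC[C@H](Cl)C(C)(C)O3)CC/C(=N\[S@](=O)C(C)(C)C)[C@H]2CC1 | intermediate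
16 | (R)-N-[(1R,4R,4aR,8aS)-4-[(2S,5S)-5-chloro-2,6,6-trimethyloxan-2-yl]-1,6-dimethyl-1,2,3,4,4a,7,8,8a-octahydronaphthalen-1-yl]-2-methylpropane-2-sulfinamide | CC1=C[C@H]2[C@H]([C@]3(C)CC[C@H](Cl)C(C)(C)O3)CC[C@@](C)(N[S@](=O)C(C)(C)C)[C@H]2CC1 | intermediate
17 | (1R,4R,4aR,8aS)-4-[(2S,5S)-5-chloro-2,6,6-trimethyloxan-2-yl]-1,6-dimethyl-1,2,3,4,4a,7,8,8a-octahydronaphthalen-1-aminium chloride | CC1=C[C@H]2[C@H]([C@]3(C)CC[C@H](Cl)C(C)(C)O3)CC[C@@](C)([NH3+])[C@H]2CC1.[Cl-] | intermediate
18 | N-[(1R,4R,4aR,8aS)-4-[(2S,5S)-5-chloro-2,6,6-trimethyloxan-2-yl]-1,6-dimethyl-1,2,3,4,4a,7,8,8a-octahydronaphthalen-1-yl]formamide | CC1=C[C@H]2[C@H]([C@]3(C)CC[C@H](Cl)C(C)(C)O3)CC[C@@](C)(NC=O)[C@H]2CC1 | target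

## Step count and least certain steps

Total: 15 steps. Longest linear sequence: 15 steps (from geranyl acetate 1; all other carbon sources are purchased reagents).

**Step 12 (key step).**
- Risk: incomplete endo preference. Exo closure gives the trans-fused C1 epimer, which cannot be corrected later because the cis ketone is the less stable epimer. The vinyl ketone 13 may also oligomerise before it cyclises.
- Fallback, from 10 back to 14: ethynylmagnesium bromide gives the propargylic alcohol F1. The coupling of step 11 gives the dienynol F2, and oxidation gives the ynone F3. Heating in toluene closes both rings to the cyclohexadienyl ketone F4. With an alkyne dienophile there is no endo/exo question, and C6 is set by the same allylic control. Hydrogenation of the conjugated C1=C2 bond (H2, Pd/C, EtOAc, one equivalent) should occur on the α-face, which is not covered by the puckered ring B, and give 14 with the cis fusion.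

**Step 6.**
- Risk: proton loss from the β-chloro cation (E1) instead of capture by the hindered tertiary hydroxyl, and some capture at the secondary carbon of the chloronium (five-membered ether with inverted C14).
- Fallback, from 6 back to 7: the elimination product, allylic chloride F7, is not waste. Hg(O2CCF3)2 adds the C11 hydroxyl to its 1,1-disubstituted alkene in the Markovnikov sense (six-membered ring). Brine gives the chloromercurial F8, and NaBH4 in aqueous NaOH removes mercury to give 7. C14 is not involved.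

**Step 2.**
- Risk: ionisation of the activated trisubstituted epoxide, leading to proton loss (allylic chloride) or a 1,2-hydride shift (ketone). Configuration at C14 may also erode if external chloride opens the chloronium at its secondary carbon.
- Fallback, from 2 back to 3: pyridinium chloride in CH2Cl2 opens the epoxide at the tertiary carbon with retention at C14 to give the chlorohydrin F5. MsCl and Et3N give the mesylate F6. LiCl in DMF at 60 °C displaces the mesylate with one inversion at C14, assisted by the neighbouring chlorine, to give 3.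

**Step 13.**
- Risk: epimerisation at C1 (cis to trans ring fusion) through a titanium enolate or the enamine tautomer during the slow condensation of a hindered, α-branched ketone.
- Fallback, from 14 back to 17: hydroxylamine hydrochloride and NaOAc in EtOH at 23 °C give the oxime F9. Ph2PCl and Et3N (−40 → 23 °C) rearrange it to the N-diphenylphosphinoyl ketimine F10. CH3MgBr with CeCl3 at −78 °C adds axially under substrate control to give the phosphinamide F11. HCl in MeOH releases the amine hydrochloride 17, which is formylated as in step 15.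

## Further compounds

F1 | step 12 | (6R,7E)-6-[(2S,5S)-5-chloro-2,6,6-trimethyloxan-2-yl]-8-iodooct-7-en-1-yn-3-ol, both C3 epimers | I/C=C/[C@H]([C@]1(C)CC[C@H](Cl)C(C)(C)O1)CCC(O)C#C
F2 | step 12 | (6R,7E)-6-[(2S,5S)-5-chloro-2,6,6-trimethyloxan-2-yl]-9-methyldeca-7,9-dien-1-yn-3-ol, both C3 epimers | CC(=C)/C=C/[C@H]([C@]1(C)CC[C@H](Cl)C(C)(C)O1)CCC(O)C#C
F3 | step 12 | (6R,7E)-6-[(2S,5S)-5-chloro-2,6,6-trimethyloxan-2-yl]-9-methyldeca-7,9-dien-1-yn-3-one | CC(=C)/C=C/[C@H]([C@]1(C)CC[C@H](Cl)C(C)(C)O1)CCC(=O)C#C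
F4 | step 12 | (4R,4aS)-4-[(2S,5S)-5-chloro-2,6,6-trimethyloxan-2-yl]-6-methyl-3,4,4a,7-tetrahydronaphthalen-1(2H)-one | CC1=C[C@H]2[C@H]([C@]3(C)CC[C@H](Cl)C(C)(C)O3)CCC(=O)C2=CC1
F5 | step 2 | (2E,6R)-7-chloro-6-hydroxy-3,7-dimethyloct-2-en-1-yl acetate | CC(=O)OC/C=C(\C)CC[C@@H](O)C(C)(C)Cl
F6 | step 2 | (2E,6R)-7-chloro-3,7-dimethyl-6-[(methylsulfonyl)oxy]oct-2-en-1-yl acetate | CC(=O)OC/C=C(\C)CC[C@@H](OS(C)(=O)=O)C(C)(C)Cl
F7 | step 6 | (2R,3S,6S)-6-chloro-2-[2-(1,3-dioxan-2-yl)ethyl]-3,7-dimethyloct-7-ene-1,3-diol | OC[C@H]([C@](O)(C)CC[C@H](Cl)C(C)=C)CCC1OCCCO1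
F8 | step 6 | chloro{[(3S,6S)-3-chloro-6-[(2R)-4-(1,3-dioxan-2-yl)-1-hydroxybutan-2-yl]-2,6-dimethyloxan-2-yl]methyl}mercury, both C2 epimers | OC[C@H]([C@]1(C)CC[C@H](Cl)C(C)(C[Hg]Cl)O1)CCC2OCCCO2
F9 | step 13 | (1E,4R,4aR,8aS)-4-[(2S,5S)-5-chloro-2,6,6-trimethyloxan-2-yl]-6-methyl-3,4,4a,7,8,8a-hexahydronaphthalen-1(2H)-one oxime | CC1=C[C@H]2[C@H]([C@]3(C)CC[C@H](Cl)C(C)(C)O3)CC/C(=N\O)[C@H]2CC1
F10 | step 13 | N-[(4R,4aR,8aS)-4-[(2S,5S)-5-chloro-2,6,6-trimethyloxan-2-yl]-6-methyl-3,4,4a,7,8,8a-hexahydronaphthalen-1(2H)-ylidene]-P,P-diphenylphosphinic amide | CC1=C[C@H]2[C@H]([C@]3(C)CC[C@H](Cl)C(C)(C)O3)CCC(=NP(=O)(c4ccccc4)c4ccccc4)[C@H]2CC1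
F11 | step 13 | N-[(1R,4R,4aR,8aS)-4-[(2S,5S)-5-chloro-2,6,6-trimethyloxan-2-yl]-1,6-dimethyl-1,2,3,4,4a,7,8,8a-octahydronaphthalen-1-yl]-P,P-diphenylphosphinic amide | CC1=C[C@H]2[C@H]([C@]3(C)CC[C@H](Cl)C(C)(C)O3)CC[C@@](C)(NP(=O)(c4ccccc4)c4ccccc4)[C@H]2CC1
A1 | alternative 1 | (6R,7E)-6-[(2S)-2-hydroxy-6-methylhept-5-en-2-yl]-9-methyldeca-1,7,9-trien-3-one | CC(=C)/C=C/[C@H]([C@](O)(C)CCC=C(C)C)CCC(=O)C=C
A2 | alternative 1 | (4R,4aS,8aS)-4-[(2S)-2-hydroxy-6-methylhept-5-en-2-yl]-6-methyl-3,4,4a,7,8,8a-hexahydronaphthalen-1(2H)-one | CC1=C[C@H]2[C@H]([C@](O)(C)CCC=C(C)C)CCC(=O)[C@H]2CC1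
A3 | alternative 1 | (1R,4R,4aR,8aS)-4-[(2S)-2-hydroxy-6-methylhept-5-en-2-yl]-1,6-dimethyl-1,2,3,4,4a,7,8,8a-octahydronaphthalen-1-ol | CC1=C[C@H]2[C@H]([C@](O)(C)CCC=C(C)C)CC[C@@](C)(O)[C@H]2CC1
A4 | alternative 2 | (1R,4S)-1-methyl-4-(prop-1-en-2-yl)cyclohex-2-en-1-ol | C[C@]1(O)C=C[C@@H](C(C)=C)CC1
A5 | alternative 2 | 2-[(2S,5S)-5-chloro-2,6,6-trimethyloxan-2-yl]acetic acid | OC(=O)C[C@]1(C)CC[C@H](Cl)C(C)(C)O1
A6 | alternative 2 | (1R,4S)-1-methyl-4-(prop-1-en-2-yl)cyclohex-2-en-1-yl 2-[(2S,5S)-5-chloro-2,6,6-trimethyloxan-2-yl]acetate | C[C@]1(OC(=O)C[C@]2(C)CC[C@H](Cl)C(C)(C)O2)C=C[C@@H](C(C)=C)CC1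
A7 | alternative 2 | (1R,4aS,8aR)-1-[(2S,5S)-5-chloro-2,6,6-trimethyloxan-2-yl]-4,7-dimethyl-4a,5,6,8a-tetrahydronaphthalen-2(1H)-one | CC1=C[C@H]2[C@H]([C@]3(C)CC[C@H](Cl)C(C)(C)O3)C(=O)C=C(C)[C@H]2CC1
A8 | alternative 3 | N-(1-methyl-4-oxocyclohexa-2,5-dien-1-yl)acetamide | CC(=O)NC1(C)C=CC(=O)C=C1
A9 | alternative 3 | N-(1,6-dimethyl-4-oxo-1,4,4a,5,8,8a-hexahydronaphthalen-1-yl)acetamide, racemic, cis-fused, nitrogen cis to C8 | CC1=CC[C@@H]2[C@](C)(NC(C)=O)C=CC(=O)[C@@H]2C1
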